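The target is epicatechin-(4β→6)-catechin-(4α→6)-catechin. After removal of the benzyl ethers and of a bromine cap on C8 of the lower unit, the retrosynthesis cuts C5–C6 in ring A of the middle unit.
This cut is possible because that ring A is a phloroglucinol sharing C4a–C8a with ring C, with O1 on C8a and the upper C4 on C6. If the C7 oxygen takes the ring position of C6, the ring becomes a 2H,5H-pyrano[4,3-b]pyran-5-one (lactone C5(=O)–O6–C7) that carries C6 as a CH2 group on C7.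
Further cuts in the middle unit are C3–O/C2–H (hydroboration), O1–C2 (cyclodehydration), C2–aryl (Grignard) and C4–C4a (Michael addition of a 4-hydroxy-2-pyrone to a lower-unit enal). The pyrone itself comes from methyl acetoacetate and the 4β-acetaldehyde of epicatechin (C4–allyl bond).
Forward order: upper side chain, pyrone ring, C4–C4a bond, ring B attached, ring C closed, ring A closed (key step), deprotection.
Stereochemistry: C2/C3 of the upper and lower units come from (−)-epicatechin and (+)-catechin. The upper C4 is set by attack trans to the 3-O-benzyl group, the middle C4 by a chiral amine catalyst, and the middle C2/C3 by syn hydroboration anti to the 4-aryl group.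

Key step: step 21

Remark: pyranopyranone locants (O1, C2–C4, C4a, C5, O6, C7, C8, C8a) coincide with flavan locants, except that O6 stands where C6 will be. α/β refer to the usual flavan drawing (2-aryl groups α). EC = 3,5,7,3',4'-penta-O-benzylepicatechin-4β-yl, CAT = 8-bromo-3,5,7,3',4'-penta-O-benzylcatechin-6-yl, Ar = 3,4-bis(benzyloxy)phenyl.

Step 1
Reactants: 1 (−)-epicatechin
Product: 2 5,7,3',4'-tetra-O-benzyl-(−)-epicatechin
Conditions: BnBr (4.5 equiv), K2CO3, DMF, 0 °C → rt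
Reagents that add atoms: benzyl bromide BrCc1ccccc1
Why: Williamson ether synthesis in which K2CO3 deprotonates only the four phenols, so the aliphatic 3-OH stays free and the mild base avoids C2 epimerisation.

Step 2
Reactants: 2 5,7,3',4'-tetra-O-benzyl-(−)-epicatechin
Product: 3 3,5,7,3',4'-penta-O-benzyl-(−)-epicatechin
Conditions: NaH, BnBr, DMF, 0 °C → rt
Reagents that add atoms: benzyl bromide BrCc1ccccc1
Why: Williamson ether synthesis on the sodium alkoxide of the remaining secondary alcohol, safe now that no free phenol is left to open ring C.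

Step 3
Reactants: 3 3,5,7,3',4'-penta-O-benzyl-(−)-epicatechin
Product: 4 4β-(2-ethoxyethoxy)-3,5,7,3',4'-penta-O-benzylepicatechin
Conditions: DDQ (2 equiv), 2-ethoxyethanol (5 equiv), CH2Cl2, rt
Reagents that add atoms: 2-ethoxyethanol CCOCCO
Why: DDQ-mediated benzylic C–H oxidation in which hydride leaves C4, the position activated by the 5,7-dioxygenated ring A, and the alcohol captures the cation on the β face opposite the 3α-benzyloxy group, while unactivated benzyl ethers are left alone.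

Step 4
Reactants: 4 4β-(2-ethoxyethoxy)-3,5,7,3',4'-penta-O-benzylepicatechin
Product: 5 4β-allyl-3,5,7,3',4'-penta-O-benzylepicatechin
Conditions: allyltrimethylsilane (4 equiv), Me3SiOSO2CF3 (0.2 equiv), CH2Cl2, −78 °C
Reagents that add atoms: allyltrimethylsilane C=CC[Si](C)(C)C
Why: Hosomi–Sakurai allylation in which the silyl triflate ionises the C4 ether and the allylsilane, used in excess to outrun self-condensation, attacks the planar cation trans to the axial 3α-benzyloxy group, which sets the upper C4 as 4β.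

Step 5
Reactants: 5 4β-allyl-3,5,7,3',4'-penta-O-benzylepicatechin
Product: 7 2-(EC)acetaldehyde, via diol 6 (not isolated)
Conditions: OsO4 (2 mol %), NaIO4 (4 equiv), 2,6-lutidine, dioxane–H2O, rt
Reagents that add atoms: sodium periodate [Na+].[O-]I(=O)(=O)=O
Why: Lemieux–Johnson oxidation, since the terminal alkene is the only site that OsO4 dihydroxylates and periodate cleaves diol 6 in the same flask, with lutidine suppressing over-oxidation.

Step 6
Reactants: 7 2-(EC)acetaldehyde; 8 methyl acetoacetate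
Product: 10 methyl 5-hydroxy-3-oxo-6-(EC)hexanoate (C5 epimers), via acetoacetate dianion 9 (not isolated)
Conditions: 8, NaH then n-BuLi, THF, 0 °C; 7, −78 °C; then H2O
Reagents that add atoms: none
Why: Aldol addition of the acetoacetate dianion, which reacts only at its terminal carbon; the new carbinol centre forms unselectively and is erased in step 7.

Step 7
Reactants: 10 methyl 5-hydroxy-3-oxo-6-(EC)hexanoate
Product: 11 methyl 3,5-dioxo-6-(EC)hexanoate
Conditions: Dess–Martin periodinane (1.5 equiv), CH2Cl2, 0 °C → rt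
Reagents that add atoms: none
Why: Dess–Martin oxidation under neutral conditions turns the carbinol into the 3,5-dioxo ester without touching benzyl ethers or flavan stereocentres.

Step 8
Reactants: 11 methyl 3,5-dioxo-6-(EC)hexanoate
Product: 12 4-hydroxy-6-[(EC)methyl]-2H-pyran-2-one
Conditions: DBU (2 equiv), toluene, 60 °C
Reagents that add atoms: none
Why: Base-induced enol lactonisation of a 3,5-dioxo ester, the standard closure to a 6-substituted 4-hydroxy-2-pyrone, driven by loss of methanol and formation of the acidic pyrone.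

Step 9
Reactants: 13 (+)-catechin
Product: 14 5,7,3',4'-tetra-O-benzyl-(+)-catechin
Conditions: BnBr (4.5 equiv), K2CO3, DMF, 0 °C → rt
Reagents that add atoms: benzyl bromide BrCc1ccccc1
Why: Williamson ether synthesis selective for the four phenols, as in step 1.

Step 10
Reactants: 14 5,7,3',4'-tetra-O-benzyl-(+)-catechin
Product: 15 3,5,7,3',4'-penta-O-benzyl-(+)-catechin
Conditions: NaH, BnBr, DMF, 0 °C → rt
Reagents that add atoms: benzyl bromide BrCc1ccccc1
Why: Williamson ether synthesis on the secondary alkoxide, as in step 2.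

Step 11
Reactants: 15 3,5,7,3',4'-penta-O-benzyl-(+)-catechin
Product: 16 8-bromo-3,5,7,3',4'-penta-O-benzylcatechin
Conditions: NBS (1.0 equiv), CH2Cl2, −78 → 0 °C
Reagents that add atoms: N-bromosuccinimide O=C1CCC(=O)N1Br
Why: Electrophilic aromatic bromination; in O-protected catechins C8 is the more reactive of the two free ring A positions, so one equivalent of NBS at low temperature caps it and leaves C6 as the only nucleophilic carbon.

Step 12
Reactants: 16 8-bromo-3,5,7,3',4'-penta-O-benzylcatechin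
Product: 18 8-bromo-6-formyl-3,5,7,3',4'-penta-O-benzylcatechin, via aryl iminium chloride 17 (not isolated)
Conditions: POCl3 (3 equiv), DMF, 0 → 70 °C; then ice-water
Reagents that add atoms: N,N-dimethylformamide CN(C)C=O; water O
Why: Vilsmeier–Haack formylation at C6, the only free position of the still trioxygenated ring A, followed by hydrolysis of iminium salt 17 on aqueous work-up.

Step 13
Reactants: 18 8-bromo-6-formyl-3,5,7,3',4'-penta-O-benzylcatechin
Product: 19 (E)-3-(CAT)prop-2-enal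
Conditions: Ph3P=CHCHO (1.5 equiv), toluene, 100 °C
Reagents that add atoms: (triphenylphosphoranylidene)acetaldehyde O=CC=P(c1ccccc1)(c1ccccc1)c1ccccc1
Why: Wittig olefination with a stabilised ylide, which gives the E-enal and stops there because the product enal is deactivated by its electron-rich aryl group.

Step 14
Reactants: 12 4-hydroxy-6-[(EC)methyl]-2H-pyran-2-one; 19 (E)-3-(CAT)prop-2-enal
Product: 21 (4R)-4-(CAT)-2-hydroxy-7-[(EC)methyl]-3,4-dihydro-2H,5H-pyrano[4,3-b]pyran-5-one (lactol anomers), via open-chain aldehyde 20 (not isolated)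
Conditions: (R)-2-[diphenyl(trimethylsilyloxy)methyl]pyrrolidine (20 mol %), CH2Cl2, rt
Reagents that add atoms: none
Why: Iminium-catalysed Michael addition and hemiacetalisation, known for 4-hydroxy-2-pyrones and β-aryl enals: the bulky diphenyl(silyloxy)methyl group of the R-configured amine shields one face of the E-iminium ion, so pyrone C3 (the future C4a) bonds to the open face and sets C4 as R (aryl α), while the lactol carbon is an inconsequential anomeric mixture.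

Step 15
Reactants: 22 4-bromocatechol
Product: 23 4-bromo-1,2-bis(benzyloxy)benzene
Conditions: BnBr (2.3 equiv), K2CO3, DMF, rt
Reagents that add atoms: benzyl bromide BrCc1ccccc1
Why: Williamson ether synthesis on both phenols.

Step 16
Reactants: 21 lactol from step 14; 23 4-bromo-1,2-bis(benzyloxy)benzene
Product: 25 3-[(1R)-3-Ar-1-(CAT)-3-hydroxypropyl]-4-hydroxy-6-[(EC)methyl]-2H-pyran-2-one (carbinol epimers), via arylmagnesium bromide 24 (not isolated)
Conditions: 23, Mg, THF, 50 °C; then 21 (0.3 equiv relative to 24), THF, −20 °C → rt; then H2O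
Reagents that add atoms: none
Why: Grignard addition in which the first equivalent of 24 deprotonates the lactol, which opens to the aldehyde and a magnesium pyronate that resists attack, and the second equivalent adds to the aldehyde; the aryl bromide of CAT is inert at this temperature and the mixed carbinol configuration is removed in step 17.

Step 17
Reactants: 25 carbinol from step 16
Product: 26 3-[(1R)-3-Ar-1-(CAT)-3-oxopropyl]-4-hydroxy-6-[(EC)methyl]-2H-pyran-2-one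
Conditions: Dess–Martin periodinane (1.3 equiv), CH2Cl2, 0 °C
Reagents that add atoms: none
Why: Dess–Martin oxidation of the benzylic carbinol, chosen because its base-free medium gives the 1,5-dicarbonyl adduct no opportunity for retro-Michael cleavage at C4.

Step 18
Reactants: 26 aryl ketone from step 17
Product: 28 (4R)-2-Ar-4-(CAT)-7-[(EC)methyl]-4H,5H-pyrano[4,3-b]pyran-5-one, via cyclic hemiketal 27 (not isolated)
Conditions: p-toluenesulfonic acid monohydrate (5 mol %), 4 Å molecular sieves, toluene, 60 °C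
Reagents that add atoms: none
Why: Acid-catalysed cyclodehydration, as used for chalcone adducts of 4-hydroxycoumarins: the pyrone 4-OH adds to the aryl ketone to give hemiketal 27, which loses water to the conjugated 2-aryl-4H-pyran, closing ring C through O1 and leaving C4 untouched.

Step 19
Reactants: 28 4H-pyran from step 18
Product: 30 (2R,3S,4R)-2-Ar-4-(CAT)-3-hydroxy-7-[(EC)methyl]-3,4-dihydro-2H,5H-pyrano[4,3-b]pyran-5-one, via C3 borane 29 (not isolated)
Conditions: BH3·THF (4 equiv), THF, 0 °C → rt; then 30% H2O2, aq NaHCO3, 0 °C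
Reagents that add atoms: hydrogen peroxide OO
Why: Hydroboration–oxidation of a cyclic 2-aryl enol ether, as for flav-2-enes and glycals: boron goes to C3, away from the carbon bearing O1 and aryl, syn addition takes place on the β face opposite the pseudo-axial 4α-aryl group, and oxidation with retention gives the 2,3-trans-3,4-trans array.

Step 20
Reactants: 30 alcohol from step 19
Product: 31 (2R,3S,4R)-2-Ar-3-benzyloxy-4-(CAT)-7-[(EC)methyl]-3,4-dihydro-2H,5H-pyrano[4,3-b]pyran-5-one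
Conditions: BnBr (5 equiv), Ag2O (3 equiv), 4 Å molecular sieves, CH2Cl2, dark, rt → 40 °C
Reagents that add atoms: benzyl bromide BrCc1ccccc1
Why: Ag2O-promoted Williamson-type benzylation, which never generates a free C3 alkoxide that could displace or take over the good leaving group O1 on the neighbouring carbon.

Step 21
Reactants: 31 pyranopyranone from step 20
Product: 33 penta-O-benzylepicatechin-(4β→6)-3,3',4'-tri-O-benzylcatechin-(4α→6)-8-bromo-penta-O-benzylcatechin (free 5-OH and 7-OH on the middle unit), via ring-opened keto ester 32 (not isolated)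
Conditions: NaOMe (5 equiv), MeOH–THF 1:1, argon, sealed tube, 65 → 110 °C; then AcOH
Reagents that add atoms: none
Why: Proposed new method: methoxide adds to the lactone carbonyl C5 and cleaves C5–O6 to give methyl ester 32, in which the C7 oxygen is a ketone flanked by C8H2 and by the exocyclic CH2 that carries EC; 32 rests as the unproductive C8 dienolate, but in the protic medium this stays in equilibrium with the neutral keto ester and its CH2 enolate, which adds to the ester, expels methoxide and tautomerises to the phenoxide of 33, the thermodynamic sink. The closest known reactions are the alkoxide-induced Claisen cyclisations of 6-alkyl-4-alkoxy-2-pyrones and of 3,5-dioxo esters to phloroglucinols, which have not been run on a pyrone that is fused at C4a–C8a and fully substituted. Ring A closes in a 6-(enolendo)-exo-trig mode by forming C5–C6, and no stereocentre is created. The step needs C-acylation at the CH2 carbon, and the substrate secures it: attack through C8 would give a four-membered ring, attack through the C7 oxygen only regenerates 31, and the C4a=C8a double bond, being part of ring C, cannot leave the geometry that holds the ester and the ketone arm side by side. Connectivity cannot scramble, because the carbon bearing EC can only become C6 and the only enol-ether oxygen is O1. C4–H is cross-conjugated to the ester and therefore not acidified, the 3-O-benzyl ether removes the alkoxide that could displace O1, and every phenol of the other units is capped, so the eight existing stereocentres should survive the hot base.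

Step 22
Reactants: 33 protected trimer from step 21
Product: 34 epicatechin-(4β→6)-catechin-(4α→6)-catechin
Conditions: H2 (1 atm), Pd(OH)2/C, Et3N (1.5 equiv), THF–MeOH–H2O, rt
Reagents that add atoms: none
Why: Catalytic hydrogenolysis removes the thirteen O-benzyl groups and the aryl bromide in one operation, as is usual for benzylated, bromine-capped flavan-3-ol oligomers, and Et3N traps the HBr that could cleave the interflavan bonds.

Compound list
1 | (−)-epicatechin | Oc1cc(O)c2c(c1)O[C@H](c1ccc(O)c(O)c1)[C@H](O)C2 | starting material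
2 | 5,7,3',4'-tetra-O-benzyl-(−)-epicatechin | O(Cc5ccccc5)c1cc(OCc5ccccc5)c2c(c1)O[C@H](c4ccc(OCc5ccccc5)c(OCc5ccccc5)c4)[C@H](O)C2 | intermediate
3 | 3,5,7,3',4'-penta-O-benzyl-(−)-epicatechin | O(Cc5ccccc5)c1cc(OCc5ccccc5)c2c(c1)O[C@H](c4ccc(OCc5ccccc5)c(OCc5ccccc5)c4)[C@H](OCc5ccccc5)C2 | intermediate
4 | 4β-(2-ethoxyethoxy)-penta-O-benzylepicatechin | O(Cc5ccccc5)c1cc(OCc5ccccc5)c2c(c1)O[C@H](c4ccc(OCc5ccccc5)c(OCc5ccccc5)c4)[C@H](OCc5ccccc5)[C@H]2OCCOCC | intermediate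
5 | 4β-allyl-penta-O-benzylepicatechin | O(Cc5ccccc5)c1cc(OCc5ccccc5)c2c(c1)O[C@H](c4ccc(OCc5ccccc5)c(OCc5ccccc5)c4)[C@H](OCc5ccccc5)[C@H]2CC=C | intermediate
6 | 4β-(2,3-dihydroxypropyl)-penta-O-benzylepicatechin (side-chain epimers) | O(Cc5ccccc5)c1cc(OCc5ccccc5)c2c(c1)O[C@H](c4ccc(OCc5ccccc5)c(OCc5ccccc5)c4)[C@H](OCc5ccccc5)[C@H]2CC(O)CO | intermediate
7 | 2-(penta-O-benzylepicatechin-4β-yl)acetaldehyde | O(Cc5ccccc5)c1cc(OCc5ccccc5)c2c(c1)O[C@H](c4ccc(OCc5ccccc5)c(OCc5ccccc5)c4)[C@H](OCc5ccccc5)[C@H]2CC=O | intermediate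
8 | methyl acetoacetate | COC(=O)CC(C)=O | starting material
9 | sodium lithium dianion of methyl acetoacetate | [Na+].[Li+].COC([O-])=CC([O-])=C | intermediate
10 | methyl 5-hydroxy-3-oxo-6-(EC)hexanoate (C5 epimers) | O(Cc5ccccc5)c1cc(OCc5ccccc5)c2c(c1)O[C@H](c4ccc(OCc5ccccc5)c(OCc5ccccc5)c4)[C@H](OCc5ccccc5)[C@H]2CC(O)CC(=O)CC(=O)OC | intermediate
11 | methyl 3,5-dioxo-6-(EC)hexanoate | O(Cc5ccccc5)c1cc(OCc5ccccc5)c2c(c1)O[C@H](c4ccc(OCc5ccccc5)c(OCc5ccccc5)c4)[C@H](OCc5ccccc5)[C@H]2CC(=O)CC(=O)CC(=O)OC | intermediate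
12 | 4-hydroxy-6-[(EC)methyl]-2H-pyran-2-one | O(Cc5ccccc5)c1cc(OCc5ccccc5)c2c(c1)O[C@H](c4ccc(OCc5ccccc5)c(OCc5ccccc5)c4)[C@H](OCc5ccccc5)[C@H]2CC1=CC(O)=CC(=O)O1 | intermediate
13 | (+)-catechin | Oc1cc(O)c2c(c1)O[C@H](c1ccc(O)c(O)c1)[C@@H](O)C2 | starting material
14 | 5,7,3',4'-tetra-O-benzyl-(+)-catechin | c1c(OCc5ccccc5)cc3c(c1OCc5ccccc5)C[C@H](O)[C@@H](c4ccc(OCc5ccccc5)c(OCc5ccccc5)c4)O3 | intermediate
15 | 3,5,7,3',4'-penta-O-benzyl-(+)-catechin | c1c(OCc5ccccc5)cc3c(c1OCc5ccccc5)C[C@H](OCc5ccccc5)[C@@H](c4ccc(OCc5ccccc5)c(OCc5ccccc5)c4)O3 | intermediate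
16 | 8-bromo-penta-O-benzylcatechin | c1c(OCc5ccccc5)c(Br)c3c(c1OCc5ccccc5)C[C@H](OCc5ccccc5)[C@@H](c4ccc(OCc5ccccc5)c(OCc5ccccc5)c4)O3 | intermediate
17 | N,N-dimethyl-(CAT)methaniminium chloride | C[N+](C)=Cc1c(OCc5ccccc5)c(Br)c3c(c1OCc5ccccc5)C[C@H](OCc5ccccc5)[C@@H](c4ccc(OCc5ccccc5)c(OCc5ccccc5)c4)O3.[Cl-] | intermediate
18 | 8-bromo-6-formyl-penta-O-benzylcatechin | O=Cc1c(OCc5ccccc5)c(Br)c3c(c1OCc5ccccc5)C[C@H](OCc5ccccc5)[C@@H](c4ccc(OCc5ccccc5)c(OCc5ccccc5)c4)O3 | intermediate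
19 | (E)-3-(CAT)prop-2-enal | O=C/C=C/c1c(OCc5ccccc5)c(Br)c3c(c1OCc5ccccc5)C[C@H](OCc5ccccc5)[C@@H](c4ccc(OCc5ccccc5)c(OCc5ccccc5)c4)O3 | intermediate
20 | (3R)-3-(CAT)-3-{4-hydroxy-2-oxo-6-[(EC)methyl]-2H-pyran-3-yl}propanal | O(Cc5ccccc5)c1cc(OCc5ccccc5)c2c(c1)O[C@H](c4ccc(OCc5ccccc5)c(OCc5ccccc5)c4)[C@H](OCc5ccccc5)[C@H]2CC1=CC(O)=C(C(=O)O1)[C@@H](c1c(OCc5ccccc5)c(Br)c3c(c1OCc5ccccc5)C[C@H](OCc5ccccc5)[C@@H](c4ccc(OCc5ccccc5)c(OCc5ccccc5)c4)O3)CC=O | intermediate
21 | (4R)-4-(CAT)-2-hydroxy-7-[(EC)methyl]-3,4-dihydro-2H,5H-pyrano[4,3-b]pyran-5-one (anomers) | O(Cc5ccccc5)c1cc(OCc5ccccc5)c2c(c1)O[C@H](c4ccc(OCc5ccccc5)c(OCc5ccccc5)c4)[C@H](OCc5ccccc5)[C@H]2CC1=CC2=C(C(=O)O1)[C@@H](c1c(OCc5ccccc5)c(Br)c3c(c1OCc5ccccc5)C[C@H](OCc5ccccc5)[C@@H](c4ccc(OCc5ccccc5)c(OCc5ccccc5)c4)O3)CC(O)O2 | intermediate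
22 | 4-bromocatechol | Oc1ccc(Br)cc1O | starting material
23 | 4-bromo-1,2-bis(benzyloxy)benzene | Brc4ccc(OCc5ccccc5)c(OCc5ccccc5)c4 | intermediate
24 | 3,4-bis(benzyloxy)phenylmagnesium bromide | Br[Mg]c4ccc(OCc5ccccc5)c(OCc5ccccc5)c4 | intermediate
25 | 3-[(1R)-3-Ar-1-(CAT)-3-hydroxypropyl]-4-hydroxy-6-[(EC)methyl]-2H-pyran-2-one (carbinol epimers) | O(Cc5ccccc5)c1cc(OCc5ccccc5)c2c(c1)O[C@H](c4ccc(OCc5ccccc5)c(OCc5ccccc5)c4)[C@H](OCc5ccccc5)[C@H]2CC1=CC(O)=C(C(=O)O1)[C@@H](c1c(OCc5ccccc5)c(Br)c3c(c1OCc5ccccc5)C[C@H](OCc5ccccc5)[C@@H](c4ccc(OCc5ccccc5)c(OCc5ccccc5)c4)O3)CC(O)c4ccc(OCc5ccccc5)c(OCc5ccccc5)c4 | intermediate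
26 | 3-[(1R)-3-Ar-1-(CAT)-3-oxopropyl]-4-hydroxy-6-[(EC)methyl]-2H-pyran-2-one | O(Cc5ccccc5)c1cc(OCc5ccccc5)c2c(c1)O[C@H](c4ccc(OCc5ccccc5)c(OCc5ccccc5)c4)[C@H](OCc5ccccc5)[C@H]2CC1=CC(O)=C(C(=O)O1)[C@@H](c1c(OCc5ccccc5)c(Br)c3c(c1OCc5ccccc5)C[C@H](OCc5ccccc5)[C@@H](c4ccc(OCc5ccccc5)c(OCc5ccccc5)c4)O3)CC(=O)c4ccc(OCc5ccccc5)c(OCc5ccccc5)c4 | intermediate
27 | (4R)-2-Ar-4-(CAT)-2-hydroxy-7-[(EC)methyl]-3,4-dihydro-2H,5H-pyrano[4,3-b]pyran-5-one (hemiketal) | O(Cc5ccccc5)c1cc(OCc5ccccc5)c2c(c1)O[C@H](c4ccc(OCc5ccccc5)c(OCc5ccccc5)c4)[C@H](OCc5ccccc5)[C@H]2CC1=CC2=C(C(=O)O1)[C@@H](c1c(OCc5ccccc5)c(Br)c3c(c1OCc5ccccc5)C[C@H](OCc5ccccc5)[C@@H](c4ccc(OCc5ccccc5)c(OCc5ccccc5)c4)O3)CC(O)(c4ccc(OCc5ccccc5)c(OCc5ccccc5)c4)O2 | intermediate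
28 | (4R)-2-Ar-4-(CAT)-7-[(EC)methyl]-4H,5H-pyrano[4,3-b]pyran-5-one | O(Cc5ccccc5)c1cc(OCc5ccccc5)c2c(c1)O[C@H](c4ccc(OCc5ccccc5)c(OCc5ccccc5)c4)[C@H](OCc5ccccc5)[C@H]2CC1=CC2=C(C(=O)O1)[C@@H](c1c(OCc5ccccc5)c(Br)c3c(c1OCc5ccccc5)C[C@H](OCc5ccccc5)[C@@H](c4ccc(OCc5ccccc5)c(OCc5ccccc5)c4)O3)C=C(c4ccc(OCc5ccccc5)c(OCc5ccccc5)c4)O2 | intermediate
29 | 3β-boryl adduct of 28 (2α-Ar, 4α-CAT) | O(Cc5ccccc5)c1cc(OCc5ccccc5)c2c(c1)O[C@H](c4ccc(OCc5ccccc5)c(OCc5ccccc5)c4)[C@H](OCc5ccccc5)[C@H]2CC1=CC2=C(C(=O)O1)[C@@H](c1c(OCc5ccccc5)c(Br)c3c(c1OCc5ccccc5)C[C@H](OCc5ccccc5)[C@@H](c4ccc(OCc5ccccc5)c(OCc5ccccc5)c4)O3)[C@H](B)[C@@H](c4ccc(OCc5ccccc5)c(OCc5ccccc5)c4)O2 | intermediate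
30 | (2R,3S,4R)-2-Ar-4-(CAT)-3-hydroxy-7-[(EC)methyl]-3,4-dihydro-2H,5H-pyrano[4,3-b]pyran-5-one | O(Cc5ccccc5)c1cc(OCc5ccccc5)c2c(c1)O[C@H](c4ccc(OCc5ccccc5)c(OCc5ccccc5)c4)[C@H](OCc5ccccc5)[C@H]2CC1=CC2=C(C(=O)O1)[C@@H](c1c(OCc5ccccc5)c(Br)c3c(c1OCc5ccccc5)C[C@H](OCc5ccccc5)[C@@H](c4ccc(OCc5ccccc5)c(OCc5ccccc5)c4)O3)[C@H](O)[C@@H](c4ccc(OCc5ccccc5)c(OCc5ccccc5)c4)O2 | intermediate
31 | (2R,3S,4R)-2-Ar-3-benzyloxy-4-(CAT)-7-[(EC)methyl]-3,4-dihydro-2H,5H-pyrano[4,3-b]pyran-5-one (key-step precursor) | O(Cc5ccccc5)c1cc(OCc5ccccc5)c2c(c1)O[C@H](c4ccc(OCc5ccccc5)c(OCc5ccccc5)c4)[C@H](OCc5ccccc5)[C@H]2CC1=CC2=C(C(=O)O1)[C@@H](c1c(OCc5ccccc5)c(Br)c3c(c1OCc5ccccc5)C[C@H](OCc5ccccc5)[C@@H](c4ccc(OCc5ccccc5)c(OCc5ccccc5)c4)O3)[C@H](OCc5ccccc5)[C@@H](c4ccc(OCc5ccccc5)c(OCc5ccccc5)c4)O2 | intermediate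
32 | methyl (2R,3S,4R)-2-Ar-3-benzyloxy-4-(CAT)-6-[2-oxo-3-(EC)propyl]-3,4-dihydro-2H-pyran-5-carboxylate | O(Cc5ccccc5)c1cc(OCc5ccccc5)c2c(c1)O[C@H](c4ccc(OCc5ccccc5)c(OCc5ccccc5)c4)[C@H](OCc5ccccc5)[C@H]2CC(=O)CC2=C(C(=O)OC)[C@@H](c1c(OCc5ccccc5)c(Br)c3c(c1OCc5ccccc5)C[C@H](OCc5ccccc5)[C@@H](c4ccc(OCc5ccccc5)c(OCc5ccccc5)c4)O3)[C@H](OCc5ccccc5)[C@@H](c4ccc(OCc5ccccc5)c(OCc5ccccc5)c4)O2 | intermediate
33 | penta-O-benzylepicatechin-(4β→6)-3,3',4'-tri-O-benzylcatechin-(4α→6)-8-bromo-penta-O-benzylcatechin (key-step product) | O(Cc5ccccc5)c1cc(OCc5ccccc5)c2c(c1)O[C@H](c4ccc(OCc5ccccc5)c(OCc5ccccc5)c4)[C@H](OCc5ccccc5)[C@H]2c1c(O)cc2c(c1O)[C@@H](c1c(OCc5ccccc5)c(Br)c3c(c1OCc5ccccc5)C[C@H](OCc5ccccc5)[C@@H](c4ccc(OCc5ccccc5)c(OCc5ccccc5)c4)O3)[C@H](OCc5ccccc5)[C@@H](c4ccc(OCc5ccccc5)c(OCc5ccccc5)c4)O2 | intermediate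
34 | epicatechin-(4β→6)-catechin-(4α→6)-catechin (CNP0163146.4) | Oc1cc(O)c2c(c1)O[C@H](c1ccc(O)c(O)c1)[C@H](O)[C@H]2c1c(O)cc2c(c1O)[C@@H](c1c(O)cc3c(c1O)C[C@H](O)[C@@H](c1ccc(O)c(O)c1)O3)[C@H](O)[C@@H](c1ccc(O)c(O)c1)O2 | target

Total step count: 22. Longest linear sequence: 16 steps (steps 1–8, 14, 16–22). Steps 9–13 join at step 14 and step 15 joins at step 16.

Steps most likely to fail

Step 21. The ring-opened ester may stay parked as its C8 dienolate and relactonise on work-up, so that C5–C6 bond formation never competes. At the temperature needed, methoxide may also exchange with O1 at C8a and unzip ring C. The fallback uses known chemistry, sets out from 16 and 4 and returns to the route at 34. It takes the middle ring A from catechin and makes both interflavan bonds by Lewis-acid coupling under bromine capping. Oxidation of 16 with DDQ and 2-ethoxyethanol gives 8-bromo-4β-(2-ethoxyethoxy)-penta-O-benzylcatechin F1. Condensation of F1 with an excess of 16, whose only free ring A position is C6, under Me3SiOSO2CF3 at −78 °C gives 8-bromo-penta-O-benzylcatechin-(4α→6)-8-bromo-penta-O-benzylcatechin F2, the aryl group entering trans to the 3-O-benzyl group. The one nucleophilic carbon left in F2, C6 of its upper half, is then alkylated with 4 under the same promoter to give penta-O-benzylepicatechin-(4β→6)-8-bromo-penta-O-benzylcatechin-(4α→6)-8-bromo-penta-O-benzylcatechin F3. Hydrogenolysis over Pd(OH)2/C with Et3N, as in step 22, gives 34.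

Step 19. Once boron sits on C3 it is anti-periplanar to the C2–O1 bond, and O1 leaves about as well as a carboxylate, so β-elimination with opening of ring C may outrun oxidation. Slow addition next to the bulky C4 aryl group also gives borane time to reduce the lactone. The fallback sets out from 28 and returns at 30. It replaces hydroboration by oxidation followed by ionic reduction. Dihydroxylation with OsO4 (catalytic) and N-methylmorpholine N-oxide on the β face, opposite the 4α-aryl group, gives the 2,3-dihydroxy hemiketal (3S,4R)-2-Ar-4-(CAT)-2,3-dihydroxy-7-[(EC)methyl]-3,4-dihydro-2H,5H-pyrano[4,3-b]pyran-5-one F4. Reduction of F4 with an excess of Et3SiH and BF3·OEt2 at −78 °C delivers hydride axially to the aryl-stabilised C2 cation, which places the aryl group equatorial and gives 30.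

Step 14. The enal carries an electron-rich, doubly ortho-substituted aryl group, so conjugate addition may be slow and reversible. 1,2-Condensation followed by oxa-electrocyclisation may take over, and facial selectivity may erode. The fallback sets out from 18 and 12 and returns at 28, bypassing steps 13–18. It gives up catalyst control in favour of a shorter, acid-mediated assembly. Claisen–Schmidt condensation of 18 with 3,4-bis(benzyloxy)acetophenone F5 (KOH, EtOH–THF) gives the chalcone (E)-1-Ar-3-(CAT)prop-2-en-1-one F6. Tandem Michael addition and cyclodehydration of 12 with F6 under AuCl3/AgOTf in toluene gives 28 together with its C4 epimer (4S)-2-Ar-4-(CAT)-7-[(EC)methyl]-4H,5H-pyrano[4,3-b]pyran-5-one F7. The two are diastereomers, so F7 can be removed by chromatography.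

Further compounds
F1 | step 21 | 8-bromo-4β-(2-ethoxyethoxy)-penta-O-benzylcatechin | c1c(OCc5ccccc5)c(Br)c3c(c1OCc5ccccc5)[C@H](OCCOCC)[C@H](OCc5ccccc5)[C@@H](c4ccc(OCc5ccccc5)c(OCc5ccccc5)c4)O3
F2 | step 21 | 8-bromo-penta-O-benzylcatechin-(4α→6)-8-bromo-penta-O-benzylcatechin | c1c(OCc5ccccc5)c(Br)c2c(c1OCc5ccccc5)[C@@H](c1c(OCc5ccccc5)c(Br)c3c(c1OCc5ccccc5)C[C@H](OCc5ccccc5)[C@@H](c4ccc(OCc5ccccc5)c(OCc5ccccc5)c4)O3)[C@H](OCc5ccccc5)[C@@H](c4ccc(OCc5ccccc5)c(OCc5ccccc5)c4)O2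
F3 | step 21 | penta-O-benzylepicatechin-(4β→6)-8-bromo-penta-O-benzylcatechin-(4α→6)-8-bromo-penta-O-benzylcatechin | O(Cc5ccccc5)c1cc(OCc5ccccc5)c2c(c1)O[C@H](c4ccc(OCc5ccccc5)c(OCc5ccccc5)c4)[C@H](OCc5ccccc5)[C@H]2c1c(OCc5ccccc5)c(Br)c2c(c1OCc5ccccc5)[C@@H](c1c(OCc5ccccc5)c(Br)c3c(c1OCc5ccccc5)C[C@H](OCc5ccccc5)[C@@H](c4ccc(OCc5ccccc5)c(OCc5ccccc5)c4)O3)[C@H](OCc5ccccc5)[C@@H](c4ccc(OCc5ccccc5)c(OCc5ccccc5)c4)O2
F4 | step 19 | (3S,4R)-2-Ar-4-(CAT)-2,3-dihydroxy-7-[(EC)methyl]-3,4-dihydro-2H,5H-pyrano[4,3-b]pyran-5-one | O(Cc5ccccc5)c1cc(OCc5ccccc5)c2c(c1)O[C@H](c4ccc(OCc5ccccc5)c(OCc5ccccc5)c4)[C@H](OCc5ccccc5)[C@H]2CC1=CC2=C(C(=O)O1)[C@@H](c1c(OCc5ccccc5)c(Br)c3c(c1OCc5ccccc5)C[C@H](OCc5ccccc5)[C@@H](c4ccc(OCc5ccccc5)c(OCc5ccccc5)c4)O3)[C@H](O)C(O)(c4ccc(OCc5ccccc5)c(OCc5ccccc5)c4)O2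
F5 | step 14 | 3,4-bis(benzyloxy)acetophenone | CC(=O)c4ccc(OCc5ccccc5)c(OCc5ccccc5)c4
F6 | step 14 | (E)-1-Ar-3-(CAT)prop-2-en-1-one | O=C(c4ccc(OCc5ccccc5)c(OCc5ccccc5)c4)/C=C/c1c(OCc5ccccc5)c(Br)c3c(c1OCc5ccccc5)C[C@H](OCc5ccccc5)[C@@H](c4ccc(OCc5ccccc5)c(OCc5ccccc5)c4)O3
F7 | step 14 | (4S)-2-Ar-4-(CAT)-7-[(EC)methyl]-4H,5H-pyrano[4,3-b]pyran-5-one | O(Cc5ccccc5)c1cc(OCc5ccccc5)c2c(c1)O[C@H](c4ccc(OCc5ccccc5)c(OCc5ccccc5)c4)[C@H](OCc5ccccc5)[C@H]2CC1=CC2=C(C(=O)O1)[C@H](c1c(OCc5ccccc5)c(Br)c3c(c1OCc5ccccc5)C[C@H](OCc5ccccc5)[C@@H](c4ccc(OCc5ccccc5)c(OCc5ccccc5)c4)O3)C=C(c4ccc(OCc5ccccc5)c(OCc5ccccc5)c4)O2
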